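**The sum.** I begin with a sum. Saturday's flask at 40.0 min holds 71.8% of its Z as Z and 26.9% as J, together 98.7%, and Wednesday's holds 99.2%. The balance closes within the scatter, so the fraction of Z left tells me what has reacted.

all flasks: Z 0.050 M
- Saturday's: Q 0.037 M; run made earlier
- Wednesday's: Q 0.045 M; run made earlier
- alder: Q 0.0500 M; time 40 min
- larch: Q 0.0650 M; time 40 min

| run | time / min | Z / % | J / % |
|---|---|---|---|
| Saturday's | 3.00 | 83.9 | 15.5 |
| Saturday's | 8.00 | 78.7 | 21.9 |
| Saturday's | 15.0 | 77.5 | 23.6 |
| Saturday's | 40.0 | 71.8 | 26.9 |
| Wednesday's | 3.00 | 80.8 | 21.0 |
| Wednesday's | 8.00 | 74.8 | 26.4 |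
| Wednesday's | 15.0 | 72.9 | 27.9 |
| Wednesday's | 40.0 | 65.7 | 33.5 |

(readings scatter by 1 percentage point)

* part of the Z that has reacted at the end, alder
* part of the Z that has reacted at the end, larch
* what raising the concentration of Q from its lowest to its highest value here does to the part of the Z that has reacted (changes below 5 percentage points count as none) (it rises / no change / it falls)



**The take.** One minus the fraction left, times [Z], gives the Z consumed. Divided by the [Q] charged, this gives 0.381 on Saturday and 0.381 on Wednesday. One point of scatter moves such a figure by 0.0135. I carry the mean, 0.381, as the take: the moles of Z consumed by 40 min per mole of Q charged, an apparent stoichiometry.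

**First numbers.** Multiplying the take by [Q]/[Z] gives 38.1% for alder and 49.5% for larch.

**Weak link.** The straight line in Q is the weak link, since larch lies beyond both runs and Z thins as it reacts. So I reckon again with the fraction left, supposing that each slice of Q removes a fixed share of the remaining Z. The logarithm of one over the fraction left, per [Q], reads 9.14 /M, which gives 36.7% for alder and 44.8% for larch. I commit to the midpoints, 37.4% and 47.2%, a rise of 9.8 percentage points, more than the 5 points that counts. The forecast gives 37% and 46%, lower than mine for larch, and its answer on the trend is it rises, in its words “Conversion rises with Q”.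

**The result.** The flask gives 37.8% for alder and 47.7% for larch, so it rises by 9.9 points.

    Q + L ⇌ E, settled at all times (K = 30000 /M)
    J → G (k = 6.90 × 10⁻⁴ /min)
    Z + Q ⇌ L + J (K = 0.600, k = 3.20 /M/min)
    Q ⇌ X (K = 5.40, k = 0.250 /min)

**Not at rest.** Reckoned from these results, the take is 0.378 in alder and 0.367 in larch. In a neighbour flask, the same as alder but with 0.12 M of Q, my take promises 91.5%, but that flask gives 76.6%. The take belongs to 40 min, and alder is still moving: at 400 min, ten times as long, its J has gone from 36.9% to 34.8% while G has climbed from 0.848% to 10.4%. The Z reacted by then reaches 45.2% in alder and 57.5% in larch.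

Readings and results are calculated with made-up constants, noise included.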